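**Retrosynthetic overview**
1. Feature: the B-ring benzene C3a'–C4'–C5'–C6'–C7'–C7a' shares its C3a'–C7a' edge with the dihydrofuran (bridge O1'–C2'–C3') and carries only one other group, chromone C3 at C5'. It can therefore be read as the cyclotrimer of a 3-oxa-1,6-diyne and a 3-ethynylchromone.
2. Key cut: C3a'–C7a', C4'–C5' and C6'–C7' are broken together, giving ynol ether diyne 15 and alkyne 21. A SiEt3 group on the ynol terminus (later C7') steers the chromone to C5' and is exchanged for H at the end.
3. Diyne 15: C2' comes from methyl (R)-glycidate 1 (MeMgBr, BOM acetal, acetylide opening of the epoxide) and the ynol carbons from trichloroethylene 8. The tertiary oxygen carries an acetal, because a silyl ether there would migrate to the vicinal alkoxide that the ynol ether synthesis needs.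
4. Alkyne 21: phloroacetophenone 16 by dibenzylation, enaminone iodocyclisation and Sonogashira coupling.
5. Ring order: ring A is bought, pyranone ring C forms in step 9, dihydrofuran and ring B form together in step 12. Hydrogenolysis and protodesilylation follow.

Key step: step 12

Remark: primed locants refer to the 2,3-dihydrobenzofuran unit (O1', C2', C3', C3a', C4'–C7', C7a'). The descriptor in the target SMILES corresponds to (R) at C2', the same spatial arrangement as in methyl (R)-glycidate, so no inversion is planned.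

Step 1
Reactants: 1 methyl (R)-glycidate
Product: 3 2-[(2R)-oxiran-2-yl]propan-2-ol, via epoxy methyl ketone 2 (not isolated)
Conditions: MeMgBr (2.2 equiv), THF, −78 → −20 °C; aq NH4Cl; careful concentration (volatile), used crude
Reagents that add atoms: methylmagnesium bromide, C[Mg]Br
Why: Double Grignard addition to an ester: at low temperature attack on the ester carbonyl of 1 and on the still more reactive ketone 2 outruns opening of the epoxide, and C2', which is bought with 1, keeps its (R) configuration because none of its four bonds is touched.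

Step 2
Reactants: 3 2-[(2R)-oxiran-2-yl]propan-2-ol
Product: 4 (2R)-2-{2-[(benzyloxy)methoxy]propan-2-yl}oxirane
Conditions: BOMCl (1.5 equiv), i-Pr2NEt (3 equiv), Bu4NI (10 mol %), CH2Cl2, 0 °C → rt
Reagents that add atoms: benzyl chloromethyl ether (BOMCl), ClCOCc1ccccc1
Why: Acetal protection by O-alkylation with an α-chloro ether under amine base works on tertiary alcohols and needs no alkoxide, so that Payne rearrangement of the epoxy alcohol is shut out; the acetal cannot migrate to the neighbouring oxygen in step 4 as a silyl group would.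

Step 3
Reactants: 4 (2R)-2-{2-[(benzyloxy)methoxy]propan-2-yl}oxirane; 5 trimethylsilylacetylene
Product: 7 (3R)-2-[(benzyloxy)methoxy]-2-methyl-6-(trimethylsilyl)hex-5-yn-3-ol, via lithium trimethylsilylacetylide 6 (not isolated)
Conditions: 5 (1.5 equiv), n-BuLi, THF, −78 °C; BF3·OEt2 (1.5 equiv); then 4, −78 °C
Reagents that add atoms: none
Why: Yamaguchi–Hirao alkynylation: the BF3-activated monosubstituted epoxide is opened by the acetylide in SN2 fashion at its unhindered CH2 (the later C3'), so that the C2'–O bond and with it the (R) configuration are kept.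

Step 4
Reactants: 7 (3R)-2-[(benzyloxy)methoxy]-2-methyl-6-(trimethylsilyl)hex-5-yn-3-ol; 8 trichloroethylene
Product: 11 {(4R)-5-[(benzyloxy)methoxy]-4-{[(E)-1,2-dichloroethenyl]oxy}-5-methylhex-1-yn-1-yl}trimethylsilane, via potassium alkoxide 9 (not isolated), via dichloroacetylene 10 (not isolated)
Conditions: KH (2.2 equiv), THF, 0 °C, 10 min; 8 (1.1 equiv), −50 °C → rt (10 is made and consumed in situ only)
Reagents that add atoms: none
Why: Dichlorovinyl ether synthesis from trichloroethylene: base-induced loss of HCl from 8 gives 10, the alkoxide 9 adds to it in anti fashion and proton transfer gives the (E)-1,2-dichlorovinyl ether, the slim linear electrophile being easier to reach for the hindered alkoxide than the silicon of the alkynylsilane, and the O–C2' bond is not involved.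

Step 5
Reactants: 11 (E)-1,2-dichlorovinyl ether of 7
Product: 14 {(4R)-5-[(benzyloxy)methoxy]-5-methyl-4-{[(triethylsilyl)ethynyl]oxy}hex-1-yn-1-yl}trimethylsilane, via chloroalkynyl ether 12 (not isolated), via lithium alkoxyacetylide 13 (not isolated)
Conditions: n-BuLi (2.2 equiv), THF, −78 → −40 °C; TESCl (1.3 equiv), −78 → 0 °C; pH 7–8 work-up, Et3N-deactivated SiO2, kept cold
Reagents that add atoms: chlorotriethylsilane, CC[Si](Cl)(CC)CC
Why: Elimination/exchange route from dichlorovinyl ethers to metalated ynol ethers: n-BuLi removes the vinylic proton, loss of LiCl gives 12, Cl/Li exchange gives 13 and C-silylation caps the later C7', all of it at temperatures at which the propargylic CH2 is not metalated and the ynol ether does not fragment.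

Step 6
Reactants: 14 bis-silylated diyne
Product: 15 ({[(3R)-2-[(benzyloxy)methoxy]-2-methylhex-5-yn-3-yl]oxy}ethynyl)triethylsilane
Conditions: K2CO3 (0.3 equiv), MeOH–THF 1:1, 0 °C, stopped as soon as 14 is consumed
Reagents that add atoms: none
Why: Base-catalysed methanolysis of alkynylsilanes falls off steeply with the size of the groups on silicon, so that C(sp)–SiMe3 should be cleaved well before C(sp)–SiEt3 (the differentiation in use for unsymmetrically capped diynes), while the ynol ether, which is sensitive to acid and heat only, and the BOM acetal are inert to the cold basic medium.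

Step 7
Reactants: 16 2,4,6-trihydroxyacetophenone
Product: 17 1-[2,4-bis(benzyloxy)-6-hydroxyphenyl]ethan-1-one
Conditions: BnBr (2.05 equiv), K2CO3 (2.2 equiv), DMF, rt → 40 °C
Reagents that add atoms: benzyl bromide, BrCc1ccccc1
Why: Williamson etherification: with two equivalents of halide two phenols are alkylated, while the remaining ortho phenol, tied up in a hydrogen bond to the ketone, stays free for the later ring closure.

Step 8
Reactants: 17 1-[2,4-bis(benzyloxy)-6-hydroxyphenyl]ethan-1-one
Product: 18 (E)-1-[2,4-bis(benzyloxy)-6-hydroxyphenyl]-3-(dimethylamino)prop-2-en-1-one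
Conditions: DMF dimethyl acetal (3 equiv), toluene, 95 °C
Reagents that add atoms: N,N-dimethylformamide dimethyl acetal, COC(OC)N(C)C
Why: Condensation of an aryl methyl ketone with an amide acetal gives the vinylogous amide (enaminone), which supplies C2 of the chromone and is held E by conjugation.

Step 9
Reactants: 18 enaminone
Product: 19 5,7-bis(benzyloxy)-3-iodo-4H-chromen-4-one
Conditions: I2 (1.5 equiv), CHCl3, rt; aq Na2S2O3
Reagents that add atoms: iodine, II
Why: Enaminone iodocyclisation: iodination at the α-carbon gives an iminium ion, the free phenol adds to it and loss of dimethylamine closes pyranone ring C with iodine in place at C3.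

Step 10
Reactants: 19 5,7-bis(benzyloxy)-3-iodo-4H-chromen-4-one; 5 trimethylsilylacetylene
Product: 20 5,7-bis(benzyloxy)-3-[(trimethylsilyl)ethynyl]-4H-chromen-4-one
Conditions: PdCl2(PPh3)2 (3 mol %), CuI (6 mol %), Et3N (3 equiv), THF, rt
Reagents that add atoms: none
Why: Sonogashira coupling of an electron-poor vinylic iodide proceeds at room temperature, and a tertiary amine is used as base because primary and secondary amines add to C2 of chromones and open the ring.

Step 11
Reactants: 20 5,7-bis(benzyloxy)-3-[(trimethylsilyl)ethynyl]-4H-chromen-4-one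
Product: 21 5,7-bis(benzyloxy)-3-ethynyl-4H-chromen-4-one
Conditions: TBAF (1.1 equiv), AcOH (1.2 equiv), THF, 0 °C
Reagents that add atoms: none
Why: Fluoride-induced protodesilylation of an alkynylsilane, buffered with acetic acid so that no basic nucleophile is present that could attack the electrophilic C2 of the alkynylchromone.

Step 12
Reactants: 15 ynol ether diyne; 21 5,7-bis(benzyloxy)-3-ethynyl-4H-chromen-4-one
Product: 22 5,7-bis(benzyloxy)-3-[(2R)-2-{2-[(benzyloxy)methoxy]propan-2-yl}-7-(triethylsilyl)-2,3-dihydro-1-benzofuran-5-yl]-4H-chromen-4-one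
Conditions: Cp*RuCl(cod) (10 mol %), 21 (2.0 equiv), ClCH2CH2Cl, 20–25 °C, Ar; 15 added by syringe pump over 4 h; never above 40 °C
Reagents that add atoms: none
Why: Proposed new method: cod is displaced, both alkynes of 15 bind to the Cp*RuCl fragment and couple oxidatively to a bicyclic ruthenacyclopentadiene (C3a'–C7a' formed), 21 then adds across the less hindered Ru–C4' terminus, and reductive elimination completes C4'–C5' and C6'–C7' and sets the arene free. The closest known reaction types are the metal-catalysed [2+2+2] cycloadditions of ynamide-tethered 1,6-diynes with alkynes (indolines) and of phenol-linked aryl ynol ether diynes (dibenzofurans); an alkyl ynol ether on an sp3 tether has not been shown to take part, hence the label. The dihydrofuran ring closes in the oxidative coupling, as the five-membered ring that the three-atom tether O1'–C2'–C3' fuses onto the metallacycle, and the benzene ring closes in the insertion/reductive elimination sequence, driven by aromatisation. No stereocentre is created; C2' lies on the tether, none of its bonds reacts, and the neutral medium at room temperature offers no path for epimerisation. The selectivity needed is regiochemical, chromone at C5' and not at C6': Cp*RuCl catalysts join 1,6-diynes capped at one end with terminal alkynes to the meta isomer, because the substituted carbon of 21 bonds to the free terminus C4' and its CH end takes the place next to the bulky C7'–SiEt3. The silyl cap, the slow addition of 15 and the excess of 21 hold back self-reaction of 15, and the temperature ceiling protects the secondary alkyl ynol ether from retro-ene loss of silylketene.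

Step 13
Reactants: 22 protected 7'-silyl isoflavone
Product: 24 5,7-dihydroxy-3-[(2R)-2-(2-hydroxypropan-2-yl)-7-(triethylsilyl)-2,3-dihydro-1-benzofuran-5-yl]-4H-chromen-4-one, via tertiary hemiformal 23 (not isolated)
Conditions: H2 (1 atm), 10 % Pd/C, EtOAc–MeOH 1:1, rt, stopped after uptake of 3 equiv H2
Reagents that add atoms: none
Why: Catalytic hydrogenolysis of the three benzylic C–O bonds frees both phenols and turns the BOM acetal into hemiformal 23, which loses formaldehyde, while the aryl–Si bond, C2' and, with controlled hydrogen uptake, the chromone C2=C3 bond are left alone.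

Step 14
Reactants: 24 7'-triethylsilyl triol
Product: 25 5,7-dihydroxy-3-[(2R)-2-(2-hydroxypropan-2-yl)-2,3-dihydro-1-benzofuran-5-yl]-4H-chromen-4-one (target)
Conditions: CF3CO2H–CH2Cl2 1:4, H2O (2 equiv), 0 °C → rt; aq NaHCO3
Reagents that add atoms: none
Why: Electrophilic ipso-protodesilylation: C7' lies ortho to the donor O1', so that protonation at the silicon-bearing carbon is favoured (β-silicon effect) and loss of the silyl group leaves C7'–H, while the tertiary alcohol is slow to ionise because its cation would sit next to the electron-withdrawing C2'–O1' bond.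

**Compound list**
1 | methyl (R)-glycidate (methyl (2R)-oxirane-2-carboxylate) | COC(=O)[C@H]1CO1 | starting material
2 | 1-[(2R)-oxiran-2-yl]ethan-1-one | CC(=O)[C@H]1CO1 | intermediate
3 | 2-[(2R)-oxiran-2-yl]propan-2-ol | CC(C)(O)[C@H]1CO1 | intermediate
4 | (2R)-2-{2-[(benzyloxy)methoxy]propan-2-yl}oxirane | CC(C)(OCOCc1ccccc1)[C@H]1CO1 | intermediate
5 | trimethylsilylacetylene | C#C[Si](C)(C)C | starting material
6 | lithium trimethylsilylacetylide | [Li]C#C[Si](C)(C)C | intermediate
7 | (3R)-2-[(benzyloxy)methoxy]-2-methyl-6-(trimethylsilyl)hex-5-yn-3-ol | CC(C)(OCOCc1ccccc1)[C@H](O)CC#C[Si](C)(C)C | intermediate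
8 | trichloroethylene | ClC=C(Cl)Cl | starting material
9 | potassium alkoxide of 7 | CC(C)(OCOCc1ccccc1)[C@H]([O-])CC#C[Si](C)(C)C.[K+] | intermediate
10 | dichloroacetylene | ClC#CCl | intermediate
11 | {(4R)-5-[(benzyloxy)methoxy]-4-{[(E)-1,2-dichloroethenyl]oxy}-5-methylhex-1-yn-1-yl}trimethylsilane | CC(C)(OCOCc1ccccc1)[C@@H](CC#C[Si](C)(C)C)O/C(Cl)=C\Cl | intermediate
12 | (R)-chloroethynyl ether of 7 | CC(C)(OCOCc1ccccc1)[C@@H](CC#C[Si](C)(C)C)OC#CCl | intermediate
13 | (R)-lithium alkoxyacetylide | CC(C)(OCOCc1ccccc1)[C@@H](CC#C[Si](C)(C)C)OC#C[Li] | intermediate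
14 | {(4R)-5-[(benzyloxy)methoxy]-5-methyl-4-{[(triethylsilyl)ethynyl]oxy}hex-1-yn-1-yl}trimethylsilane | CC(C)(OCOCc1ccccc1)[C@@H](CC#C[Si](C)(C)C)OC#C[Si](CC)(CC)CC | intermediate
15 | ({[(3R)-2-[(benzyloxy)methoxy]-2-methylhex-5-yn-3-yl]oxy}ethynyl)triethylsilane | CC(C)(OCOCc1ccccc1)[C@@H](CC#C)OC#C[Si](CC)(CC)CC | intermediate
16 | 2,4,6-trihydroxyacetophenone | CC(=O)c1c(O)cc(O)cc1O | starting material
17 | 1-[2,4-bis(benzyloxy)-6-hydroxyphenyl]ethan-1-one | CC(=O)c1c(O)cc(OCc2ccccc2)cc1OCc1ccccc1 | intermediate
18 | (E)-1-[2,4-bis(benzyloxy)-6-hydroxyphenyl]-3-(dimethylamino)prop-2-en-1-one | CN(C)/C=C/C(=O)c1c(O)cc(OCc2ccccc2)cc1OCc1ccccc1 | intermediate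
19 | 5,7-bis(benzyloxy)-3-iodo-4H-chromen-4-one | O=c1c(I)coc2cc(OCc3ccccc3)cc(OCc3ccccc3)c12 | intermediate
20 | 5,7-bis(benzyloxy)-3-[(trimethylsilyl)ethynyl]-4H-chromen-4-one | C[Si](C)(C)C#Cc1coc2cc(OCc3ccccc3)cc(OCc3ccccc3)c2c1=O | intermediate
21 | 5,7-bis(benzyloxy)-3-ethynyl-4H-chromen-4-one | C#Cc1coc2cc(OCc3ccccc3)cc(OCc3ccccc3)c2c1=O | intermediate
22 | 5,7-bis(benzyloxy)-3-[(2R)-2-{2-[(benzyloxy)methoxy]propan-2-yl}-7-(triethylsilyl)-2,3-dihydro-1-benzofuran-5-yl]-4H-chromen-4-one | CC(C)(OCOCc1ccccc1)[C@H]1Cc2cc(-c3coc4cc(OCc5ccccc5)cc(OCc5ccccc5)c4c3=O)cc([Si](CC)(CC)CC)c2O1 | intermediate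
23 | (R)-7'-triethylsilyl hemiformal (tertiary O–CH2OH, both phenols free) | CC(C)(OCO)[C@H]1Cc2cc(-c3coc4cc(O)cc(O)c4c3=O)cc([Si](CC)(CC)CC)c2O1 | intermediate
24 | 5,7-dihydroxy-3-[(2R)-2-(2-hydroxypropan-2-yl)-7-(triethylsilyl)-2,3-dihydro-1-benzofuran-5-yl]-4H-chromen-4-one | CC(C)(O)[C@H]1Cc2cc(-c3coc4cc(O)cc(O)c4c3=O)cc([Si](CC)(CC)CC)c2O1 | intermediate
25 | 5,7-dihydroxy-3-[(2R)-2-(2-hydroxypropan-2-yl)-2,3-dihydro-1-benzofuran-5-yl]-4H-chromen-4-one | CC(C)(O)[C@H]1Cc2cc(-c3coc4cc(O)cc(O)c4c3=O)ccc2O1 | target

**Step count and risks**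

Total step count: 14. Longest linear sequence: 9 (steps 1–6, then 12–14). The chromone arm (steps 7–11) is convergent.

**Step 12.** The risks are these:
- The hindered, electron-rich silyl ynol ether may not turn over on ruthenium.
- 15 may react with itself through its free alkyne end.
- The C5'/C6' selectivity may erode.

In the fallback ring B is bought instead of built, and only the dihydrofuran is closed, all by known chemistry. It sets out from epoxide 4 and iodochromone 19.
- 4-Bromo-1-fluoro-2-iodobenzene is converted with i-PrMgCl·LiCl (THF, −20 °C) into (5-bromo-2-fluorophenyl)magnesium chloride F1.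
- Under CuI catalysis this opens 4 at its CH2 to give (2R)-1-(5-bromo-2-fluorophenyl)-3-[(benzyloxy)methoxy]-3-methylbutan-2-ol F2.
- t-BuOK in THF–DMF (60–80 °C) closes the ring by intramolecular SNAr at C–F, without touching the C2'–O bond, to give (2R)-2-{2-[(benzyloxy)methoxy]propan-2-yl}-5-bromo-2,3-dihydro-1-benzofuran F3.
- Miyaura borylation (B2pin2, PdCl2(dppf), KOAc, dioxane, 85 °C) gives the pinacol boronate F4.
- Suzuki–Miyaura coupling with 19 (PdCl2(dppf), aq K2CO3, DME, 70 °C) gives the silicon-free protected isoflavone F5.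
- Hydrogenolysis under the conditions of step 13 passes through the hemiformal F6 and comes back to the route at target 25.

**Step 4.** The potassium alkoxide may attack the alkynyl–SiMe3 group and transfer silicon to oxygen, or the hindered alkoxide may add too slowly. In the fallback the two ynol carbons are brought in as a vinyl ether under nearly neutral conditions, so no free alkoxide is needed. It sets out from alcohol 7.
- Iridium-catalysed vinyl transfer (vinyl acetate, [Ir(cod)Cl]2, Na2CO3, toluene, 100 °C) gives the (R)-vinyl ether F7.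
- Br2 (1.0 equiv, CH2Cl2, −78 °C) adds to the far more electron-rich enol ether double bond to give the 1,2-dibromoethyl ether F8, as epimers at the bromoacetal carbon.
- Et3N removes HBr to give the (Z)-2-bromovinyl ether F9.
- LDA (2.2 equiv, THF, −78 → −30 °C) effects anti elimination and deprotonation. The route is rejoined at lithium alkoxyacetylide 13, before the TESCl quench of step 5.

**Step 6.** The ynol-side silyl group may be lost together with SiMe3. The alkoxy-substituted acetylide is the better leaving group, and this offsets part of the steric advantage. In the fallback the two alkyne caps differ in the element and not only in size. It sets out from 13.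
- 13 is quenched with chlorotriethylgermane in place of TESCl to give the germyl/silyl-capped diyne F10.
- Alkynyl–germanium bonds are much slower than alkynyl–silicon bonds in base solvolysis, so K2CO3/MeOH should remove SiMe3 only and give the germyl ynol ether diyne F11.
- Cycloaddition with 21 as in step 12 gives the 7'-triethylgermyl protected isoflavone F12.
- Hydrogenolysis as in step 13 gives, through the germyl hemiformal F13, the 7'-triethylgermyl triol F14.
- Acid protodegermylation under the conditions of step 14 comes back to the route at 25. Aryl–Ge bonds are cleaved by acid faster than aryl–Si bonds.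

**Further compounds**
F1 | step 12 | (5-bromo-2-fluorophenyl)magnesium chloride | Fc1ccc(Br)cc1[Mg]Cl
F2 | step 12 | (2R)-1-(5-bromo-2-fluorophenyl)-3-[(benzyloxy)methoxy]-3-methylbutan-2-ol | CC(C)(OCOCc1ccccc1)[C@H](O)Cc1cc(Br)ccc1F
F3 | step 12 | (2R)-2-{2-[(benzyloxy)methoxy]propan-2-yl}-5-bromo-2,3-dihydro-1-benzofuran | CC(C)(OCOCc1ccccc1)[C@H]1Cc2cc(Br)ccc2O1
F4 | step 12 | (2R)-2-{2-[(benzyloxy)methoxy]propan-2-yl}-5-(4,4,5,5-tetramethyl-1,3,2-dioxaborolan-2-yl)-2,3-dihydro-1-benzofuran | CC(C)(OCOCc1ccccc1)[C@H]1Cc2cc(B3OC(C)(C)C(C)(C)O3)ccc2O1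
F5 | step 12 | 5,7-bis(benzyloxy)-3-[(2R)-2-{2-[(benzyloxy)methoxy]propan-2-yl}-2,3-dihydro-1-benzofuran-5-yl]-4H-chromen-4-one | CC(C)(OCOCc1ccccc1)[C@H]1Cc2cc(-c3coc4cc(OCc5ccccc5)cc(OCc5ccccc5)c4c3=O)ccc2O1
F6 | step 12 | (R)-hemiformal of the target (tertiary O–CH2OH) | CC(C)(OCO)[C@H]1Cc2cc(-c3coc4cc(O)cc(O)c4c3=O)ccc2O1
F7 | step 4 | (R)-vinyl ether of 7 | CC(C)(OCOCc1ccccc1)[C@@H](CC#C[Si](C)(C)C)OC=C
F8 | step 4 | (R)-1,2-dibromoethyl ether of 7 (epimers at the bromoacetal carbon) | CC(C)(OCOCc1ccccc1)[C@@H](CC#C[Si](C)(C)C)OC(Br)CBr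
F9 | step 4 | (R)-(Z)-2-bromovinyl ether of 7 | CC(C)(OCOCc1ccccc1)[C@@H](CC#C[Si](C)(C)C)O/C=C\Br
F10 | step 6 | {(4R)-5-[(benzyloxy)methoxy]-5-methyl-4-{[(triethylgermyl)ethynyl]oxy}hex-1-yn-1-yl}trimethylsilane | CC(C)(OCOCc1ccccc1)[C@@H](CC#C[Si](C)(C)C)OC#C[Ge](CC)(CC)CC
F11 | step 6 | ({[(3R)-2-[(benzyloxy)methoxy]-2-methylhex-5-yn-3-yl]oxy}ethynyl)triethylgermane | CC(C)(OCOCc1ccccc1)[C@@H](CC#C)OC#C[Ge](CC)(CC)CC
F12 | step 6 | 5,7-bis(benzyloxy)-3-[(2R)-2-{2-[(benzyloxy)methoxy]propan-2-yl}-7-(triethylgermyl)-2,3-dihydro-1-benzofuran-5-yl]-4H-chromen-4-one | CC(C)(OCOCc1ccccc1)[C@H]1Cc2cc(-c3coc4cc(OCc5ccccc5)cc(OCc5ccccc5)c4c3=O)cc([Ge](CC)(CC)CC)c2O1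
F13 | step 6 | (R)-7'-triethylgermyl hemiformal | CC(C)(OCO)[C@H]1Cc2cc(-c3coc4cc(O)cc(O)c4c3=O)cc([Ge](CC)(CC)CC)c2O1
F14 | step 6 | 5,7-dihydroxy-3-[(2R)-2-(2-hydroxypropan-2-yl)-7-(triethylgermyl)-2,3-dihydro-1-benzofuran-5-yl]-4H-chromen-4-one | CC(C)(O)[C@H]1Cc2cc(-c3coc4cc(O)cc(O)c4c3=O)cc([Ge](CC)(CC)CC)c2O1
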